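Readings and results were computed for substances that don't exist; scatter was added.

The south-west run has the strongest early signal: 17% of E after 10.0 min at [J] = 0.41 M, with a scatter of 2 percentage points. So I read the exchange constant there, taking the start as a straight line:

k = E / (t [J]) = 0.0415 /M/min

| setting | east | west | south-west | violet | blue | grey | ochre | red |
|---|---|---|---|---|---|---|---|---|
| L | 0.11 M | 0.11 M | 0.11 M | 0.11 M | 0.11 M | 0.11 M | 0.11 M | 0.11 M |
| J | 0.035 M | 0.13 M | 0.41 M | 0.0300 M | 0.0600 M | 0.120 M | 0.250 M | 0.500 M |
| remark | run made earlier | run made earlier | run made earlier |  |  |  |  |  |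
| time |  |  |  | 3.0 h | 3.0 h | 3.0 h | 3.0 h | 3.0 h |

- east (time / min: E / %): 10.0: 2; 20.0: 3; 40.0: 3; 60.0: 10; 120: 11
- west (time / min: E / %): 10.0: 7; 20.0: 11; 40.0: 16; 60.0: 21; 120: 22
- south-west (time / min: E / %): 10.0: 17; 20.0: 29; 40.0: 31; 60.0: 32; 120: 27

(readings scatter by 2 percentage points)

- "hardly changes" means that all values lie within two and a half points (for a concentration: within two and a half percent of the largest)

1. amount of E at the end, in percent of the L charged for violet, blue, grey, ochre, red, in this order
2. how that number moves from the first to the last of them (falls, then rises / rises all the way / rises, then falls / hardly changes / falls all the way)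

First I turn [J]. By hand, the reciprocal of k[J] is the pseudo-first-order time of L, with [J] held at its charge, and more J shortens it. The readings agree: after 10.0 min, E stands at 2%, 7% and 17% in east, west and south-west.

Then I turn the time. By hand, if a further exchange follows at a like rate, E is a middle stage, so it should climb for about one such time and then lose ground. In south-west that time is 58.8 min, and E goes from 32% at 60.0 min to 27% at 120 min. That drop of 5 points is a hint against the scatter.

With the time at 3.0 h, both settings meet in one quantity:

[J]c = 1 / (k t) = 0.134 M

This is the turning concentration, the [J] at which a run of this length holds one exchange time. Below it E should still be climbing at the end, and above it E should already be passing on. Grey lies below it and ochre above it, so I expect the row to turn between them. [J]c holds J at its charge, but J runs down, so I expect the row to turn somewhat higher.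

The forecast gives 10%, 15%, 21%, 27%, 24%, so rises, then falls: a slow drain “cuts the top two values and probably puts the maximum near 0.25 M”. Its peak stands at ochre, where mine stands between grey and ochre.

The flask gives 11.9%, 19.3%, 26.1%, 25.9%, 15.3%, so rises, then falls.

    L + J ⇌ Q + E (K = 1.90, k = 8.90 × 10⁻⁴ /M/s)
    E + J ⇌ Q + Z (K = 1.60, k = 9.00 × 10⁻⁴ /M/s)
    Z + J ⇌ Q + G (K = 82.0, k = 6.90 × 10⁻⁴ /M/s)
    L ⇌ D (K = 0.790, k = 8.80 × 10⁻⁵ /s)

The forecast and the flask part at red, 24% against 15.3%, and the row turns at [J] = 0.17 M, above my 0.134 M. In red, J stands at 68.5% of its charge at 1.50 h, with E at 25.0% and G at 22.9%, and by 3.00 h G stands at 47.6%. Ochre, with [J]c giving it an exchange time of 1.61 h, holds E at 30.2% at 1.50 h and 25.9% at 3.00 h.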